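**Fixed sum.** In a closed flask the substrate counted in ring, open dimer and the rest stays equal to the charge. So I ask how long a charge can feed the products.

| setting | maple | birch | flask |
|---|---|---|---|
| solid substrate | 21 mM | 33 mM | 15 mM |
| remark | run made earlier | run made earlier |  |
| time |  |  | 80 min |

| run | time / min | ring / % | open dimer / % |
|---|---|---|---|
| maple | 10.0 | 0 | 2 |
| maple | 20.0 | 9 | 4 |
| maple | 30.0 | 13 | 9 |
| maple | 40.0 | 16 | 11 |
| maple | 50.0 | 25 | 15 |
| maple | 60.0 | 31 | 19 |
| birch | 4.00 | 3 | 0 |
| birch | 12.0 | 4 | 2 |
| birch | 25.0 | 6 | 3 |
| birch | 40.0 | 13 | 4 |
| birch | 50.0 | 17 | 8 |
| birch | 60.0 | 18 | 10 |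

(standard deviation of a reading: 1.5 percentage points)

- a species is counted by the solid substrate in it: one open dimer counts as two
- given per volume of solution although it is solid: solid substrate
- what was read earlier has a scatter of 1.5 percentage points, one standard deviation
- at the start none of the solid substrate is in solution

* how much ring the flask holds at 80 min, in percent of the solid substrate charged
* how much open dimer the flask holds at 80 min, in percent of the solid substrate charged

**Two times.** At 60.0 min, the maple run holds 10.5 mM of substrate in products and the birch run 9.24 mM, though their charges are 21 mM and 33 mM. I read this as a zero-order supply of about 0.165 mM min⁻¹.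

**Charge life.** I divide the asked flask's c(solid substrate) by that supply and get 91.2 min, the charge life. Dissolved substrate also takes a share, so the solid should end sooner. The asked 80 min is 0.877 of the charge life. The steady supply would put 87.7% of the charge in products, and I expect less.

**Forecast.** It gives 54% ring (47% to 60%) and 30% open dimer (25% to 35%): “Rates would then fall, the second-order dimer route most, so I shade both values down.”

**Result.** The flask holds 56.3% ring, inside the forecast's range, and 17.1% open dimer, below that range.

    starting material → ring (k = 0.0210 min⁻¹)
    2 starting material ⇌ open dimer (K = 51.0 M⁻¹, k = 1.80 M⁻¹ min⁻¹)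
    starting material → decomposition product (k = 3.60 × 10⁻⁵ min⁻¹)
    solid substrate ⇌ starting material, rate k4*(cs4 - [starting material]) while solid is left; crystals form when [starting material] > cs4 (solubility = 9.20 mM, k = 0.0680 min⁻¹)

**Past the solid.** This flask's solid stands at 18.1% at 40.0 min and 0% at 80.0 min, a time earlier than the charge life. In this flask at 80 min, starting material is made at 0.399 of the rate it is used up, each step taken net, and the relaxation half-life of starting material and open dimer by that step alone, both ways together, is 10.8 min, short against that time. The neighbour flask charged with 9.0 mM has a charge life of 54.5 min, and at 80.0 min it holds 0% solid and 10.6% open dimer.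

(The earlier runs and the new flask are calculated from invented constants; noise was put on by code.)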